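The numbers in the tables are calculated on assumed constants, noise included.

The nucleophile enters at a steady rate, so the amount fed grows in a straight line with time. Suppose the electrophile falls at a rate proportional to itself and to the nucleophile fed so far: a pseudo-first-order loss whose rate constant climbs along that line. The integral of a straight line is a triangle, which gives a bench rule: over a feed, the dose counts as half of itself held for the whole feed. The logarithm of one over the fraction of electrophile left therefore grows with the square of time and in proportion to the dose.

all flasks: electrophile 0.20 M
- zeta: nucleophile 1.1 equiv (fed, over 2.0 min); free base 1.6 equiv; run made earlier; the fed solution adds 0.10 times the starting volume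
- gamma: nucleophile 1.1 equiv (fed, over 2.0 min); free base 2.7 equiv; run made earlier; the fed solution adds 0.10 times the starting volume
- beta: nucleophile 1.1 equiv (fed, over 2.0 min); free base 3.9 equiv; run made earlier; the fed solution adds 0.10 times the starting volume
- Wednesday's: nucleophile 1.10 equiv (fed, over 2.0 min); free base 2.00 equiv; the fed solution adds 0.10 times the starting volume; time 2.0 min
- Monday's: nucleophile 1.10 equiv (fed, over 2.0 min); free base 4.00 equiv; the fed solution adds 0.10 times the starting volume; time 2.0 min

| run | time / s | electrophile / % | target / % |
|---|---|---|---|
| zeta | 10.0 | 100.2 | 0.2 |
| zeta | 20.0 | 97.5 | 1.2 |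
| zeta | 50.0 | 93.9 | 5.7 |
| zeta | 120 | 77.5 | 21.9 |
| gamma | 15.0 | 98.4 | 0 |
| gamma | 40.0 | 96.1 | 2.8 |
| gamma | 80.0 | 88.9 | 9.5 |
| gamma | 120 | 77.4 | 19.2 |
| beta | 30.0 | 96.1 | 2.5 |
| beta | 60.0 | 92.3 | 6.7 |
| beta | 90.0 | 85.8 | 13.9 |
| beta | 120 | 75.8 | 20.3 |

(readings scatter by 1 percentage point)

- part of the electrophile that has reacted at the end, Wednesday's
- part of the electrophile that has reacted at the end, Monday's
- what raising the equivalents of free base from its lowest to its highest value here does to the part of the electrophile that has reacted (changes below 5 percentage points count as none) (it falls / no change / it rises)

- every charge counts on the volume at the start, and the solution that is fed holds the whole dose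

The gamma run tests the square. From its 77.4% left at 120 s, the rule puts 89.2% at 80.0 s, and the reading is 88.9%. The mean of the three end readings gives 0.239. This is the feed slope, the logarithm of one over the fraction of electrophile left at the end of the feed, per equivalent dosed. Free base gets no term in it: its charge spans a factor of 2.44, yet the end readings differ by 1.7 percentage points against a scatter of 1 point.

The triangle ends with the feed, where the ratio of time to dosing time reaches one. Wednesday's and Monday's both have a ratio of 1.00, so they stand on that border, still inside. My own reckoning with 1.10 equiv gives 23.1% reacted in both flasks. The forecast says 23% for Wednesday's, 23.5% for Monday's and no change, since the reaction “looks essentially zero order in base”.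

Wednesday's reaches 22.3% and Monday's 22.4%: no change, a difference of 0.011 points.

    target → over-reaction product (k = 0.00221 /s)
    acid set free + free base ⇌ salt of the base, settled at all times (K = 4.66 /M)
    electrophile + nucleophile ⇌ acid set free + target (K = 0.749, k = 0.0296 /M/s)
    nucleophile + acid set free ⇌ protonated nucleophile, settled at all times (K = 5200 /M)

Monday's stays low in part because the dose comes in over the feed and the time is short: given at once it reaches 35.1%, and read at 20.0 min it reaches 58.3%. Its own slope is 0.230, and its answer moves by 5 points at 1.38 equiv of nucleophile. For a neighbour of Monday's charged with 4.40 equiv of nucleophile, the feed slope leaves 34.9% of the electrophile, and that flask holds 33.7%.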